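**Plan**

- Retrosynthesis first cuts the two C2–CH3 bonds of the dimethylpyran. Pyran C2 (bonded to O1, two methyls and the cis C3=C4 alkene) is then the carbonyl carbon of a coumarin fused to the catechol ring, which is the feature that allows a double methyl addition.
- The coumarin is cut at C3=C4 and O1–C2 (salicylaldehyde + ketenylidene ylide), the aldehyde at C4a–CHO, and the propane linker at the aryl–CH2 bond of the resorcinol ring (B-alkyl Suzuki).
- Forward: an allyl/prenyl catechol fragment (from 2-bromo-4,5-dihydroxybenzaldehyde) and a 1,1-dimethylallyl bromoresorcinol fragment (aromatic Claisen) are joined through the C3 chain. Formylation and ylide annulation then close the pyranone ring, the only ring made before the key step.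
- Double methyl addition opens that lactone to a cis diol, mild acid closes the 2,2-dimethylpyran, and MOM removal ends the route.
- Stereochemistry: the target has no stereocentre; the cis C3=C4 geometry is fixed by the coumarin ring and carried through.

Key step: step 15

Assumption: kazinol K as drawn is achiral, so no asymmetric step is needed and the drawn structure is the single compound to be made.

Abbreviations: MOM = methoxymethyl; TIPS = triisopropylsilyl; prenyl = 3-methylbut-2-en-1-yl; Ar′ = 2,4-bis(methoxymethoxy)-5-(2-methylbut-3-en-2-yl)phenyl.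

**Catechol-ring fragment**

Step 1
Reactants: 1 2-bromo-4,5-dihydroxybenzaldehyde
Product: 2 2-bromo-5-hydroxy-4-(methoxymethoxy)benzaldehyde
Conditions: MOMCl (1.05 equiv), K2CO3 (1.1 equiv), acetone, 0 °C → rt
Reagents that add atoms: chloromethyl methyl ether (MOMCl), COCCl
Why: The 4-OH, para to the formyl group, is much the more acidic phenol, so one equivalent of weak base forms only that phenoxide and MOMCl alkylates it (regioselective Williamson-type O-alkylation, as known for 3,4-dihydroxybenzaldehyde).

Step 2
Reactants: 2 2-bromo-5-hydroxy-4-(methoxymethoxy)benzaldehyde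
Product: 3 2-bromo-4-(methoxymethoxy)-5-(triisopropylsilyloxy)benzaldehyde
Conditions: TIPSCl, imidazole, DMF, rt
Reagents that add atoms: chlorotriisopropylsilane, CC(C)[Si](Cl)(C(C)C)C(C)C
Why: Imidazole-mediated silylation of the single remaining phenol installs a fluoride-labile group that is orthogonal to MOM and should survive hydride, Grignard, borane and aqueous phosphate.

Step 3
Reactants: 3 2-bromo-4-(methoxymethoxy)-5-(triisopropylsilyloxy)benzaldehyde
Product: 4 2-allyl-4-(methoxymethoxy)-5-(triisopropylsilyloxy)benzaldehyde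
Conditions: allylSnBu3, Pd(PPh3)4 (5 mol %), toluene, 100 °C
Reagents that add atoms: allyltributylstannane, C=CC[Sn](CCCC)(CCCC)CCCC
Why: Migita–Kosugi–Stille coupling, in which the ortho-formyl group activates the C–Br bond for oxidative addition and the aldehyde, MOM and TIPS groups are inert to Pd(0).

Step 4
Reactants: 4 2-allyl-4-(methoxymethoxy)-5-(triisopropylsilyloxy)benzaldehyde
Product: 5 [2-allyl-4-(methoxymethoxy)-5-(triisopropylsilyloxy)phenyl]methanol
Conditions: NaBH4, MeOH, 0 °C
Reagents that add atoms: none
Why: Borohydride reduction of the aryl aldehyde to the benzylic alcohol leaves the allyl group and both ethers untouched.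

Step 5
Reactants: 5 [2-allyl-4-(methoxymethoxy)-5-(triisopropylsilyloxy)phenyl]methanol
Product: 6 1-allyl-2-(bromomethyl)-5-(methoxymethoxy)-4-(triisopropylsilyloxy)benzene
Conditions: CBr4, PPh3, 2,6-lutidine, CH2Cl2, 0 °C; used at once
Reagents that add atoms: carbon tetrabromide, BrC(Br)(Br)Br
Why: The Appel reaction converts the primary benzylic alcohol into the bromide under buffered, essentially neutral conditions that should leave the MOM acetal and the silyl ether intact.

Step 6
Reactants: 6 1-allyl-2-(bromomethyl)-5-(methoxymethoxy)-4-(triisopropylsilyloxy)benzene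
Product: 7 1-allyl-5-(methoxymethoxy)-2-prenyl-4-(triisopropylsilyloxy)benzene
Conditions: Me2C=CHMgBr (1.5 equiv), CuI (10 mol %), THF, −30 → 0 °C
Reagents that add atoms: (2-methylprop-1-en-1-yl)magnesium bromide, CC(C)=C[Mg]Br
Why: Copper-catalysed Kumada-type coupling of a benzylic bromide with an alkenyl Grignard reagent builds the prenyl group with its trisubstituted alkene fixed in position, since the new bond joins the benzylic carbon to a vinylic carbon and no allylic transposition is possible.

**Resorcinol-ring fragment**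

Step 7
Reactants: 8 3-hydroxyphenyl benzoate (resorcinol monobenzoate)
Product: 9 2-bromo-5-hydroxyphenyl benzoate
Conditions: NBS (1.0 equiv), MeCN, 0 °C
Reagents that add atoms: N-bromosuccinimide, O=C1CCC(=O)N1Br
Why: Electrophilic aromatic bromination is steered para to the free hydroxyl (the strongest activator; the benzoate oxygen donates weakly and the carbon between the oxygens is hindered), which puts bromine ortho to the ester oxygen and so tells the two oxygens apart.

Step 8
Reactants: 9 2-bromo-5-hydroxyphenyl benzoate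
Product: 11 2-bromo-5-[(3-methylbut-2-en-1-yl)oxy]phenol, via benzoate prenyl ether 10 (not isolated)
Conditions: prenyl bromide (1.0 equiv), K2CO3, acetone, rt; then MeOH, rt
Reagents that add atoms: 1-bromo-3-methylbut-2-ene (prenyl bromide), CC(C)=CCBr
Why: Williamson etherification of the only free phenol (the classical alkylation of resorcinol monobenzoate) is followed in the same flask by carbonate-mediated methanolysis of the aryl ester.

Step 9
Reactants: 11 2-bromo-5-[(3-methylbut-2-en-1-yl)oxy]phenol
Product: 13 4-bromo-6-(2-methylbut-3-en-2-yl)benzene-1,3-diol, via ortho-dienone 12 (not isolated)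
Conditions: PhNEt2, 185 °C, sealed tube, short reaction time
Reagents that add atoms: none
Why: Aromatic Claisen rearrangement: the [3,3] shift delivers the inverted C5 unit (1,1-dimethylallyl) to the unhindered ortho carbon para to the free OH, because the other ortho carbon lies between two oxygens and the para carbon is blocked by bromine (so no onward Cope shift), and the dienone then tautomerises to the phenol.

Step 10
Reactants: 13 4-bromo-6-(2-methylbut-3-en-2-yl)benzene-1,3-diol
Product: 14 1-bromo-2,4-bis(methoxymethoxy)-5-(2-methylbut-3-en-2-yl)benzene (Ar′–Br)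
Conditions: NaH (2.5 equiv), MOMCl (2.5 equiv), DMF, 0 °C → rt
Reagents that add atoms: chloromethyl methyl ether (MOMCl), COCCl
Why: Double Williamson-type O-alkylation of the sodium phenoxides, with NaH chosen because one hydroxyl is flanked by the tertiary alkyl group.

**Assembly and end game**

Step 11
Reactants: 7 1-allyl-5-(methoxymethoxy)-2-prenyl-4-(triisopropylsilyloxy)benzene; 14 1-bromo-2,4-bis(methoxymethoxy)-5-(2-methylbut-3-en-2-yl)benzene
Product: 16 1-(Ar′)-3-[5-(methoxymethoxy)-2-prenyl-4-(triisopropylsilyloxy)phenyl]propane, via B-alkyl-9-BBN 15 (not isolated)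
Conditions: 9-BBN (0.5 M in THF, slight excess), 0 °C → rt; then 3 M aq K3PO4, 14, Pd(OAc)2 (5 mol %), SPhos (10 mol %), THF, 65 °C
Reagents that add atoms: none
Why: Anti-Markovnikov hydroboration with 9-BBN selects the monosubstituted allyl alkene over the trisubstituted prenyl alkene by a wide margin, and the B-alkyl Suzuki–Miyaura coupling with the electron-rich ortho-alkoxy aryl bromide is run with a dialkylbiarylphosphine ligand, residual B–H being destroyed by the aqueous base before 14 (which carries a terminal vinyl group) is added.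

Step 12
Reactants: 16 1-(Ar′)-3-[5-(methoxymethoxy)-2-prenyl-4-(triisopropylsilyloxy)phenyl]propane
Product: 17 4-[3-(Ar′)propyl]-2-(methoxymethoxy)-5-prenylphenol
Conditions: TBAF (1.1 equiv), THF, 0 °C; aqueous work-up
Reagents that add atoms: none
Why: Fluoride-induced cleavage of the aryl silyl ether frees the one phenol whose only open ortho position is the future C4a, while MOM ethers and alkenes are inert.

Step 13
Reactants: 17 4-[3-(Ar′)propyl]-2-(methoxymethoxy)-5-prenylphenol
Product: 19 5-[3-(Ar′)propyl]-2-hydroxy-3-(methoxymethoxy)-6-prenylbenzaldehyde, via salicyl alcohol 18 (not isolated)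
Conditions: MgCl2 (anhydrous), Et3N, (CH2O)n, MeCN, reflux
Reagents that add atoms: formaldehyde (as paraformaldehyde), C=O
Why: Magnesium-mediated ortho-formylation (Casnati–Skattebøl): the magnesium phenoxide delivers formaldehyde only to the ortho carbon, of which just one is free, and the hydroxymethyl intermediate is oxidised in situ by a second formaldehyde through Oppenauer-type hydride transfer, while the fully protected resorcinol ring cannot react.

Step 14
Reactants: 19 5-[3-(Ar′)propyl]-2-hydroxy-3-(methoxymethoxy)-6-prenylbenzaldehyde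
Product: 21 6-[3-(Ar′)propyl]-8-(methoxymethoxy)-5-prenyl-2H-chromen-2-one, via aryl phosphoranylideneacetate 20 (not isolated)
Conditions: Ph3P=C=C=O (1.3 equiv), toluene, 90 °C
Reagents that add atoms: (triphenylphosphoranylidene)ketene, O=C=C=P(c1ccccc1)(c1ccccc1)c1ccccc1
Why: The phenol adds across the ketene C=C of the ylide to give the aryl phosphoranylideneacetate, which closes by intramolecular Wittig olefination onto the ortho aldehyde, so the lactone forms with C3=C4 necessarily cis.

Step 15
Reactants: 21 6-[3-(Ar′)propyl]-8-(methoxymethoxy)-5-prenyl-2H-chromen-2-one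
Product: 23 4-[3-(Ar′)propyl]-6-[(1Z)-3-hydroxy-3-methylbut-1-en-1-yl]-2-(methoxymethoxy)-5-prenylphenol, via cis-enone phenoxide 22 (not isolated)
Conditions: MeMgBr (5 equiv), CeCl3 (dried, 5 equiv), THF, −78 → 0 °C; then sat. aq NH4Cl, 0 °C
Reagents that add atoms: methylmagnesium bromide, C[Mg]Br
Why: Methylcerium (from MeMgBr and CeCl3) adds to the lactone carbonyl C2 of 21; the hemiketal alkoxide collapses by expelling the C8a phenoxide, which opens the lactone to the cis-enone phenoxide 22, and a second methyl adds 1,2 to that ketone, so both C2–CH3 bonds form in one operation. The closest known reaction type is the double Grignard addition to coumarins that leads, after cyclodehydration, to 2,2-dimethyl-2H-chromenes. No ring is closed (the pyranone ring is opened) and no stereocentre is created; the Z geometry of C3=C4 is inherited from the ring of 21 and should not be at risk at or below 0 °C. The step needs 1,2- over 1,4-addition and addition over enolisation of the methyl ketone in 22: the oxophilic, weakly basic cerium reagent should secure both, helped by the phenoxide-bearing aryl group that deactivates the enone β-carbon and by the prenyl group on C5, peri to C4, which shields that carbon. The MOM acetals and both isoprenoid side chains are inert to the reagent, and the cold neutral quench should keep 23 from cyclising prematurely.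

Step 16
Reactants: 23 4-[3-(Ar′)propyl]-6-[(1Z)-3-hydroxy-3-methylbut-1-en-1-yl]-2-(methoxymethoxy)-5-prenylphenol
Product: 24 6-[3-(Ar′)propyl]-8-(methoxymethoxy)-2,2-dimethyl-5-prenyl-2H-chromene (tris-MOM kazinol K)
Conditions: PPTS (10 mol %), CH2Cl2, rt
Reagents that add atoms: none
Why: Acid-catalysed cyclodehydration: ionisation of the tertiary cinnamyl-type alcohol gives an allyl cation/o-quinone methide that the ortho phenol oxygen captures to close the six-membered pyran, which the cis alkene makes possible, and PPTS is too weak to cleave the MOM acetals.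

Step 17
Reactants: 24 6-[3-(Ar′)propyl]-8-(methoxymethoxy)-2,2-dimethyl-5-prenyl-2H-chromene
Product: 25 kazinol K, 4-{3-[8-hydroxy-2,2-dimethyl-5-(3-methylbut-2-en-1-yl)-2H-chromen-6-yl]propyl}-6-(2-methylbut-3-en-2-yl)benzene-1,3-diol
Conditions: HCl (2 M in MeOH), rt → 40 °C
Reagents that add atoms: none
Why: Acid-catalysed acetal exchange with methanol removes the three MOM ethers as dimethoxymethane, and dilute acid near room temperature should be tolerated by the chromene, the prenyl group (no ortho hydroxyl) and the 1,1-dimethylallyl group (cyclisation would need a secondary cation).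

**Compound list**

1 | 2-bromo-4,5-dihydroxybenzaldehyde | O=Cc1cc(O)c(O)cc1Br | starting material
2 | 2-bromo-5-hydroxy-4-(methoxymethoxy)benzaldehyde | O=Cc1cc(O)c(OCOC)cc1Br | intermediate
3 | 2-bromo-4-(methoxymethoxy)-5-(triisopropylsilyloxy)benzaldehyde | O=Cc1cc(O[Si](C(C)C)(C(C)C)C(C)C)c(OCOC)cc1Br | intermediate
4 | 2-allyl-4-(methoxymethoxy)-5-(triisopropylsilyloxy)benzaldehyde | O=Cc1cc(O[Si](C(C)C)(C(C)C)C(C)C)c(OCOC)cc1CC=C | intermediate
5 | [2-allyl-4-(methoxymethoxy)-5-(triisopropylsilyloxy)phenyl]methanol | OCc1cc(O[Si](C(C)C)(C(C)C)C(C)C)c(OCOC)cc1CC=C | intermediate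
6 | 1-allyl-2-(bromomethyl)-5-(methoxymethoxy)-4-(triisopropylsilyloxy)benzene | BrCc1cc(O[Si](C(C)C)(C(C)C)C(C)C)c(OCOC)cc1CC=C | intermediate
7 | 1-allyl-5-(methoxymethoxy)-2-prenyl-4-(triisopropylsilyloxy)benzene | CC(C)=CCc1cc(O[Si](C(C)C)(C(C)C)C(C)C)c(OCOC)cc1CC=C | intermediate
8 | 3-hydroxyphenyl benzoate (resorcinol monobenzoate) | O=C(Oc1cccc(O)c1)c1ccccc1 | starting material
9 | 2-bromo-5-hydroxyphenyl benzoate | O=C(Oc1cc(O)ccc1Br)c1ccccc1 | intermediate
10 | 2-bromo-5-[(3-methylbut-2-en-1-yl)oxy]phenyl benzoate | O=C(Oc1cc(OCC=C(C)C)ccc1Br)c1ccccc1 | intermediate (not isolated)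
11 | 2-bromo-5-[(3-methylbut-2-en-1-yl)oxy]phenol | CC(C)=CCOc1ccc(Br)c(O)c1 | intermediate
12 | 4-bromo-3-hydroxy-6-(2-methylbut-3-en-2-yl)cyclohexa-2,4-dien-1-one | O=C1C=C(O)C(Br)=CC1C(C)(C)C=C | intermediate (not isolated)
13 | 4-bromo-6-(2-methylbut-3-en-2-yl)benzene-1,3-diol | C=CC(C)(C)c1cc(Br)c(O)cc1O | intermediate
14 | 1-bromo-2,4-bis(methoxymethoxy)-5-(2-methylbut-3-en-2-yl)benzene | C=CC(C)(C)c1cc(Br)c(OCOC)cc1OCOC | intermediate
15 | 9-{3-[5-(methoxymethoxy)-2-prenyl-4-(triisopropylsilyloxy)phenyl]propyl}-9-borabicyclo[3.3.1]nonane | CC(C)=CCc1cc(O[Si](C(C)C)(C(C)C)C(C)C)c(OCOC)cc1CCCB1C2CCCC1CCC2 | intermediate (not isolated)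
16 | 1-(Ar′)-3-[5-(methoxymethoxy)-2-prenyl-4-(triisopropylsilyloxy)phenyl]propane | C=CC(C)(C)c1cc(CCCc2cc(OCOC)c(O[Si](C(C)C)(C(C)C)C(C)C)cc2CC=C(C)C)c(OCOC)cc1OCOC | intermediate
17 | 4-[3-(Ar′)propyl]-2-(methoxymethoxy)-5-prenylphenol | C=CC(C)(C)c1cc(CCCc2cc(OCOC)c(O)cc2CC=C(C)C)c(OCOC)cc1OCOC | intermediate
18 | 4-[3-(Ar′)propyl]-6-(hydroxymethyl)-2-(methoxymethoxy)-5-prenylphenol | C=CC(C)(C)c1cc(CCCc2cc(OCOC)c(O)c(CO)c2CC=C(C)C)c(OCOC)cc1OCOC | intermediate (not isolated)
19 | 5-[3-(Ar′)propyl]-2-hydroxy-3-(methoxymethoxy)-6-prenylbenzaldehyde | C=CC(C)(C)c1cc(CCCc2cc(OCOC)c(O)c(C=O)c2CC=C(C)C)c(OCOC)cc1OCOC | intermediate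
20 | 4-[3-(Ar′)propyl]-2-formyl-6-(methoxymethoxy)-3-prenylphenyl (triphenylphosphoranylidene)acetate | C=CC(C)(C)c1cc(CCCc2cc(OCOC)c(OC(=O)C=P(c3ccccc3)(c3ccccc3)c3ccccc3)c(C=O)c2CC=C(C)C)c(OCOC)cc1OCOC | intermediate (not isolated)
21 | 6-[3-(Ar′)propyl]-8-(methoxymethoxy)-5-prenyl-2H-chromen-2-one (key-step precursor) | C=CC(C)(C)c1cc(CCCc2cc(OCOC)c3OC(=O)C=Cc3c2CC=C(C)C)c(OCOC)cc1OCOC | intermediate
22 | (3Z)-4-{3-[3-(Ar′)propyl]-6-hydroxy-5-(methoxymethoxy)-2-prenylphenyl}but-3-en-2-one (formed as its phenoxide, drawn neutral) | C=CC(C)(C)c1cc(CCCc2cc(OCOC)c(O)c(/C=C\C(C)=O)c2CC=C(C)C)c(OCOC)cc1OCOC | intermediate (not isolated)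
23 | 4-[3-(Ar′)propyl]-6-[(1Z)-3-hydroxy-3-methylbut-1-en-1-yl]-2-(methoxymethoxy)-5-prenylphenol (key-step product) | C=CC(C)(C)c1cc(CCCc2cc(OCOC)c(O)c(/C=C\C(C)(C)O)c2CC=C(C)C)c(OCOC)cc1OCOC | intermediate
24 | 6-[3-(Ar′)propyl]-8-(methoxymethoxy)-2,2-dimethyl-5-prenyl-2H-chromene (tris-MOM kazinol K) | C=CC(C)(C)c1cc(CCCc2cc(OCOC)c3c(c2CC=C(C)C)C=CC(C)(C)O3)c(OCOC)cc1OCOC | intermediate
25 | kazinol K | C=CC(C)(C)c1cc(CCCc2cc(O)c3c(c2CC=C(C)C)C=CC(C)(C)O3)c(O)cc1O | target

**Step count and risks**

Total steps: 17. Longest linear sequence: 13 (steps 1–6 and 11–17); steps 7–10 form the convergent branch.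

Steps most likely to fail:

1. Step 9 (aromatic Claisen). The first-formed phenol may go on through the ene/retro-ene "abnormal" pathway, the hydroxyl may add to the new vinyl group, the ether may fragment with loss of isoprene, and part of the migration may go to the carbon between the two oxygens. The fallback attaches the 1,1-dimethylallyl group by cross-coupling and sets out from 9. A second NBS bromination (ortho to the hydroxyl, para to the benzoate oxygen) would give 2,4-dibromo-5-hydroxyphenyl benzoate F1. Methanolysis (K2CO3, MeOH) would give 4,6-dibromobenzene-1,3-diol F2, and MOMCl/NaH the C2-symmetric 1,5-dibromo-2,4-bis(methoxymethoxy)benzene F3. A ligand-controlled γ-selective Suzuki–Miyaura coupling of one equivalent of prenylboronic acid pinacol ester at either of the two equivalent C–Br bonds would then give 14, where the route is rejoined.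

2. Step 13 (ortho-formylation). C–C bond formation at the crowded carbon between the hydroxyl and the prenyl-bearing carbon may be slow, and O-methoxymethylation of the phenol by formaldehyde/methanol, or a carbonyl-ene reaction of the new aldehyde with the neighbouring prenyl group, may compete. The fallback builds the pyranone without an aldehyde and sets out from 17. Esterification with propiolic acid (DCC, CH2Cl2, 0 °C) would give 4-[3-(Ar′)propyl]-2-(methoxymethoxy)-5-prenylphenyl propiolate F4. Gold(I)-catalysed intramolecular hydroarylation (6-endo closure onto the only free ortho carbon) would then give coumarin 21 directly, where the route is rejoined before the key step.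

3. Step 15 (double methyl addition). The second methyl may add in conjugate fashion to the ring-opened enone, or the methyl ketone may be enolised so that the reaction stops after one addition. The fallback reaches the chromene through an o-quinone methide and sets out from 19. Addition of excess (2-methylprop-1-enyl)magnesium bromide to the aldehyde would give 4-[3-(Ar′)propyl]-6-(1-hydroxy-3-methylbut-2-en-1-yl)-2-(methoxymethoxy)-5-prenylphenol F5. Mild acid (PPTS) or gentle warming would dehydrate it to the o-quinone methide, whose oxa-6π electrocyclisation closes the 2,2-dimethylpyran and gives 24, where the route is rejoined.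

**Further compounds**

F1 | step 9 | 2,4-dibromo-5-hydroxyphenyl benzoate | O=C(Oc1cc(O)c(Br)cc1Br)c1ccccc1
F2 | step 9 | 4,6-dibromobenzene-1,3-diol | Oc1cc(O)c(Br)cc1Br
F3 | step 9 | 1,5-dibromo-2,4-bis(methoxymethoxy)benzene | COCOc1cc(OCOC)c(Br)cc1Br
F4 | step 13 | 4-[3-(Ar′)propyl]-2-(methoxymethoxy)-5-prenylphenyl propiolate | C=CC(C)(C)c1cc(CCCc2cc(OCOC)c(OC(=O)C#C)cc2CC=C(C)C)c(OCOC)cc1OCOC
F5 | step 15 | 4-[3-(Ar′)propyl]-6-(1-hydroxy-3-methylbut-2-en-1-yl)-2-(methoxymethoxy)-5-prenylphenol (racemic) | C=CC(C)(C)c1cc(CCCc2cc(OCOC)c(O)c(C(O)C=C(C)C)c2CC=C(C)C)c(OCOC)cc1OCOC
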